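**Retrosynthetic overview**
1. The hydroperoxide comes last, by Markovnikov O2/silane hydroperoxidation of an isopropenyl group followed by fluoride desilylation. The 5-OH comes from a 5-F. The C6 side chain comes from lithiation between F and OMe, addition to 3-methylbutanal, and elimination.
2. Pyranone ring C comes from C-acylation of a ring-B benzoxepinone enolate with 2,6-difluoro-4-methoxybenzoyl chloride, then O-arylation with loss of one F.
3. The oxepine ring comes from SNAr of the (S)-carbinol oxygen of a γ-hydroxy aryl ketone on the ring-B fluoride.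
4. The key C–C bond is the bridge CH2–CH(O). A ketone homoenolate (β-zincio ketone from opening of a 1-arylcyclopropanol) adds to methacrolein under a chiral titanium catalyst, which sets the only stereocentre.
5. Ring order: cyclopropane (made, then opened), then oxepine, then ring C. Rings A and B are bought.

Assumption: the [C@@H] centre is read as (S). Tetracycles are named with flavone numbering (O1, C2 to C8a, ring B primed). "Bridge" means the unit C3-CH2-CH(R)-O-C2' that closes the oxepine, and (S) refers to its CH(R) carbon.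

**Step 1**
Reactants: 1 methyl 2-fluoro-4-hydroxybenzoate
Product: 2 methyl 2-fluoro-4-(triisopropylsilyloxy)benzoate
Conditions: TIPSCl (1.1 equiv), imidazole (2 equiv), DMF, rt
Reagents that add atoms: triisopropylsilyl chloride, CC(C)[Si](Cl)(C(C)C)C(C)C
Why: Imidazole-promoted O-silylation (substitution at silicon) masks the acidic phenol for the organometallic steps, and TIPS is chosen because it is the most base-stable common phenol silyl ether yet leaves with fluoride in the last step; no stereocentre is involved.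

**Step 2**
Reactants: 2 methyl 2-fluoro-4-(triisopropylsilyloxy)benzoate
Product: 3 1-[2-fluoro-4-(triisopropylsilyloxy)phenyl]cyclopropan-1-ol
Conditions: EtMgBr (2.6 equiv), Ti(OiPr)4 (0.3 equiv), THF, 0 °C to rt; aq NH4Cl
Reagents that add atoms: ethylmagnesium bromide, CC[Mg]Br (supplies the CH2CH2 unit)
Why: Kulinkovich cyclopropanation, in which the titanacyclopropane formed from two EtMgBr on tetravalent titanium acts as a 1,2-dicarbanion on the ester and closes to the 1-arylcyclopropanol, tolerates aryl fluorides and silyl ethers; no stereocentre is formed.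

**Step 3 (key step)**
Reactants: 3 1-[2-fluoro-4-(triisopropylsilyloxy)phenyl]cyclopropan-1-ol; 4 methacrolein
Product: 6 (S)-1-[2-fluoro-4-(triisopropylsilyloxy)phenyl]-4-hydroxy-5-methylhex-5-en-1-one, via zinc homoenolate 5 (not isolated)
Conditions: Zn(CH2SiMe3)2 (1.05 equiv), toluene, 0 to 40 °C; then Ti(OiPr)4 (1.2 equiv), (1R,2R)-1,2-bis(trifluoromethanesulfonamido)cyclohexane (10 mol%), 4 (1.5 equiv, slow addition), −20 °C; aq NH4Cl
Reagents that add atoms: bis(trimethylsilylmethyl)zinc, C[Si](C)(C)C[Zn]C[Si](C)(C)C (its atoms are kept only in 5)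
Why: Proposed new method: the zinc alkoxide of 3 opens by strain-releasing β-carbon elimination to the carbonyl-chelated β-zincio ketone 5, so that the ketone β-carbon becomes the nucleophile (homoaldol addition of a ketone homoenolate), the CH2SiMe3 group on zinc is a non-transferable dummy, and the titanium complex of the (R,R)-bis(sulfonamide) passes the functionalised alkyl group to the Si face of the enal as it does with other alkylzincs and so gives the (S)-carbinol, the closest known reaction types being the titanium bis(sulfonamide)-catalysed enantioselective addition of mixed functionalised diorganozincs to α-substituted enals, the homoaldol addition of zinc and titanium ester homoenolates, and the dialkylzinc-induced opening of cyclopropanols to zinc homoenolates.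

**Step 4**
Reactants: 6 (S)-1-[2-fluoro-4-(triisopropylsilyloxy)phenyl]-4-hydroxy-5-methylhex-5-en-1-one
Product: 7 (S)-2-(prop-1-en-2-yl)-8-(triisopropylsilyloxy)-3,4-dihydro-1-benzoxepin-5(2H)-one
Conditions: KN(SiMe3)2 (1.1 equiv), THF (0.02 M), 0 to 55 °C
Reagents that add atoms: none
Why: Intramolecular SNAr (addition-elimination) of the potassium alkoxide on the fluoride ortho to the ketone closes the seven-membered ether at high dilution, ketone enolisation being a reversible dead end while fluoride loss is irreversible, and the C–O bond at the stereocentre is never broken so (S) is retained.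

**Step 5**
Reactants: 7 (S)-2-(prop-1-en-2-yl)-8-(triisopropylsilyloxy)-3,4-dihydro-1-benzoxepin-5(2H)-one; 8 2,6-difluoro-4-methoxybenzoic acid
Product: 11 (S)-5-fluoro-7-methoxy-4'-(triisopropylsilyloxy)flavone bearing the bridge C3-CH2-CH(isopropenyl)-O-C2', via acid chloride 9 (not isolated), via lithium diketonate 10 (not isolated)
Conditions: 8, (COCl)2, cat. DMF, CH2Cl2, rt, evaporate; 7, LiN(SiMe3)2 (2.2 equiv), THF, −78 °C, add 9, to 0 °C; then DMF, 60 °C
Reagents that add atoms: oxalyl chloride, O=C(Cl)C(=O)Cl (its chlorine is kept only in 9)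
Why: Claisen-type C-acylation of the lithium enolate followed by intramolecular SNAr O-arylation of the diketonate (lithium-assisted loss of the fluoride ortho to the new ketone) builds ring C, the two fluorines of 9 are equivalent so only one chromone can form, and the remote non-acidic stereocentre is untouched.

**Step 6**
Reactants: 11 (S)-5-fluoro-7-methoxy-4'-(triisopropylsilyloxy)flavone bearing the bridge C3-CH2-CH(isopropenyl)-O-C2'; 12 3-methylbutanal
Product: 16 (S)-5-fluoro-7-methoxy-6-[(E)-3-methylbut-1-enyl]-4'-(triisopropylsilyloxy)flavone bearing the bridge C3-CH2-CH(isopropenyl)-O-C2', via aryllithium 13 (not isolated), via lithium carbinolate 14 (not isolated), via benzylic mesylate 15 (not isolated)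
Conditions: lithium 2,2,6,6-tetramethylpiperidide (LiTMP, from n-BuLi and the amine, 1.3 equiv), THF, −78 °C; 12 (1.5 equiv), −78 °C; MsCl (2 equiv), then DBU (4 equiv), −78 °C to 40 °C
Reagents that add atoms: lithium 2,2,6,6-tetramethylpiperidide, [Li]N1C(C)(C)CCCC1(C)C (lithium kept only in 13 and 14); methanesulfonyl chloride, CS(=O)(=O)Cl (kept only in 15)
Why: Directed ortho-lithiation takes the C6–H because it is the only ring hydrogen flanked by fluorine and methoxy (C2 and C3 of the chromone are blocked and the hindered amide does not add to the vinylogous ester), 1,2-addition to the aldehyde gives a carbinol whose configuration is irrelevant, and base-induced elimination of the strongly activated benzylic mesylate can only lose a CH2 hydrogen and gives the conjugated E-alkene with aryl and isopropyl anti.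

**Step 7**
Reactants: 16 (S)-5-fluoro-7-methoxy-6-[(E)-3-methylbut-1-enyl]-4'-(triisopropylsilyloxy)flavone bearing the bridge C3-CH2-CH(isopropenyl)-O-C2'
Product: 18 (S)-5-hydroxy-7-methoxy-6-[(E)-3-methylbut-1-enyl]-4'-(triisopropylsilyloxy)flavone bearing the bridge C3-CH2-CH(isopropenyl)-O-C2', via sulfonylethyl ether 17 (not isolated)
Conditions: MeSO2CH2CH2OH (1.5 equiv), NaH (3.5 equiv), DMF, 0 °C to rt; aq NH4Cl
Reagents that add atoms: 2-(methylsulfonyl)ethanol, CS(=O)(=O)CCO (its oxygen stays as the 5-OH)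
Why: SNAr hydroxylation with a hydroxide surrogate, in which the alkoxide displaces the 5-fluoride (ortho to C4=O and meta to both ring oxygens) and the sulfonylethyl ether then fragments by E1cB to the chelated 5-phenoxide, works at a temperature at which the bulky 4'-TIPS ether survives, and the stereocentre is not involved.

**Step 8**
Reactants: 18 (S)-5-hydroxy-7-methoxy-6-[(E)-3-methylbut-1-enyl]-4'-(triisopropylsilyloxy)flavone bearing the bridge C3-CH2-CH(isopropenyl)-O-C2'
Product: 20 CNP0171472.1 = (S)-5,4'-dihydroxy-7-methoxy-6-[(E)-3-methylbut-1-enyl]flavone bearing the bridge C3-CH2-CH[C(CH3)2OOH]-O-C2', via silyl peroxide 19 (not isolated)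
Conditions: Co(thd)2 (thd = 2,2,6,6-tetramethylheptane-3,5-dionate, 10 mol%), Et3SiH (2 equiv), O2 (1 atm), ClCH2CH2Cl, rt; then HF·pyridine, pyridine, THF, 0 °C to rt
Reagents that add atoms: dioxygen, O=O; triethylsilane, CC[SiH](CC)CC (silicon kept only in 19)
Why: Mukaiyama–Isayama hydroperoxysilylation (cobalt-hydride hydrogen atom transfer, capture of the tertiary radical by O2, silyl transfer) is Markovnikov and favours the unhindered 1,1-disubstituted alkene over the E-1,2-disubstituted styrene, whose hydrogen-accepting carbon carries an isopropyl group and whose benzylic radical is twisted out of conjugation by the two ortho oxygens, O2 capture outruns β-scission of the aryloxy group so the neighbouring (S) centre is kept, no stereocentre arises at CMe2, and buffered HF then removes both silyl groups without touching the O–O bond.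

**Compound list**
1 | methyl 2-fluoro-4-hydroxybenzoate | COC(=O)c1ccc(O)cc1F | starting material
2 | methyl 2-fluoro-4-(triisopropylsilyloxy)benzoate | COC(=O)c1ccc(O[Si](C(C)C)(C(C)C)C(C)C)cc1F | intermediate
3 | 1-[2-fluoro-4-(triisopropylsilyloxy)phenyl]cyclopropan-1-ol | OC1(CC1)c1ccc(O[Si](C(C)C)(C(C)C)C(C)C)cc1F | intermediate
4 | methacrolein (2-methylprop-2-enal) | CC(=C)C=O | starting material
5 | {3-[2-fluoro-4-(triisopropylsilyloxy)phenyl]-3-oxopropyl}(trimethylsilylmethyl)zinc, not isolated | C[Si](C)(C)C[Zn]CCC(=O)c1ccc(O[Si](C(C)C)(C(C)C)C(C)C)cc1F | intermediate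
6 | (S)-1-[2-fluoro-4-(triisopropylsilyloxy)phenyl]-4-hydroxy-5-methylhex-5-en-1-one | O=C(CC[C@H](O)C(C)=C)c1ccc(O[Si](C(C)C)(C(C)C)C(C)C)cc1F | intermediate
7 | (S)-2-(prop-1-en-2-yl)-8-(triisopropylsilyloxy)-3,4-dihydro-1-benzoxepin-5(2H)-one | O=C1CC[C@@H](C(C)=C)Oc2cc(O[Si](C(C)C)(C(C)C)C(C)C)ccc12 | intermediate
8 | 2,6-difluoro-4-methoxybenzoic acid | COc1cc(F)c(C(=O)O)c(F)c1 | starting material
9 | 2,6-difluoro-4-methoxybenzoyl chloride, not isolated | COc1cc(F)c(C(=O)Cl)c(F)c1 | intermediate
10 | 4-(2,6-difluoro-4-methoxybenzoyl) derivative of 7 (1,3-diketone, in the flask as its lithium enolate, C4 not defined), not isolated | COc1cc(F)c(C(=O)C2C[C@@H](C(C)=C)Oc3cc(O[Si](C(C)C)(C(C)C)C(C)C)ccc3C2=O)c(F)c1 | intermediate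
11 | (S)-5-fluoro-7-methoxy-4'-(triisopropylsilyloxy)flavone, bridge R = isopropenyl | COc1cc2oc3c(c(=O)c2c(F)c1)C[C@@H](C(C)=C)Oc1cc(O[Si](C(C)C)(C(C)C)C(C)C)ccc1-3 | intermediate
12 | 3-methylbutanal | CC(C)CC=O | starting material
13 | 6-lithio derivative of 11, not isolated | COc1cc2oc3c(c(=O)c2c(F)c1[Li])C[C@@H](C(C)=C)Oc1cc(O[Si](C(C)C)(C(C)C)C(C)C)ccc1-3 | intermediate
14 | lithium alkoxide of the 6-(1-hydroxy-3-methylbutyl) derivative of 11 (carbinol carbon not defined), not isolated | COc1cc2oc3c(c(=O)c2c(F)c1C(O[Li])CC(C)C)C[C@@H](C(C)=C)Oc1cc(O[Si](C(C)C)(C(C)C)C(C)C)ccc1-3 | intermediate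
15 | 6-[1-(methylsulfonyloxy)-3-methylbutyl] derivative of 11, not isolated | COc1cc2oc3c(c(=O)c2c(F)c1C(OS(C)(=O)=O)CC(C)C)C[C@@H](C(C)=C)Oc1cc(O[Si](C(C)C)(C(C)C)C(C)C)ccc1-3 | intermediate
16 | (S)-5-fluoro-7-methoxy-6-[(E)-3-methylbut-1-enyl]-4'-(triisopropylsilyloxy)flavone, bridge R = isopropenyl | COc1cc2oc3c(c(=O)c2c(F)c1/C=C/C(C)C)C[C@@H](C(C)=C)Oc1cc(O[Si](C(C)C)(C(C)C)C(C)C)ccc1-3 | intermediate
17 | 5-[2-(methylsulfonyl)ethoxy] analogue of 16, not isolated | COc1cc2oc3c(c(=O)c2c(OCCS(C)(=O)=O)c1/C=C/C(C)C)C[C@@H](C(C)=C)Oc1cc(O[Si](C(C)C)(C(C)C)C(C)C)ccc1-3 | intermediate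
18 | (S)-5-hydroxy-7-methoxy-6-[(E)-3-methylbut-1-enyl]-4'-(triisopropylsilyloxy)flavone, bridge R = isopropenyl | COc1cc2oc3c(c(=O)c2c(O)c1/C=C/C(C)C)C[C@@H](C(C)=C)Oc1cc(O[Si](C(C)C)(C(C)C)C(C)C)ccc1-3 | intermediate
19 | analogue of 18 with bridge R = C(CH3)2OOSiEt3, not isolated | COc1cc2oc3c(c(=O)c2c(O)c1/C=C/C(C)C)C[C@@H](C(C)(C)OO[Si](CC)(CC)CC)Oc1cc(O[Si](C(C)C)(C(C)C)C(C)C)ccc1-3 | intermediate
20 | CNP0171472.1, (S)-5,4'-dihydroxy-7-methoxy-6-[(E)-3-methylbut-1-enyl]flavone, bridge R = C(CH3)2OOH | COc1cc2oc3c(c(=O)c2c(O)c1/C=C/C(C)C)C[C@@H](C(C)(C)OO)Oc1cc(O)ccc1-3 | target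

**Step count and weak points**
Total step count: 8. Longest linear sequence: 8 (1 to 20). Compounds 4, 8 and 12 are bought and enter directly.

Most likely to fail, first: step 3. The zinc cyclopropoxide may open too slowly or sit on titanium, the opened species may react through its enolised form, or the ee may be low. The fallback sets out from 4 and comes back at 6. It keeps the homoenolate logic but uses a preformed ester homoenolate and builds the aryl ketone afterwards.
- ZnCl2 and [(1-ethoxycyclopropyl)oxy]trimethylsilane in ether give bis(3-ethoxy-3-oxopropyl)zinc F1, a true dialkylzinc.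
- Under the same Ti(OiPr)4/(R,R)-bis(sulfonamide) catalysis, F1 adds to 4 to give ethyl (S)-4-hydroxy-5-methylhex-5-enoate F2.
- A trace of TsOH closes F2 to (S)-5-(prop-1-en-2-yl)oxolan-2-one F3.
- In parallel, 4-bromo-3-fluorophenol is silylated to (4-bromo-3-fluorophenoxy)triisopropylsilane F4.
- iPrMgCl·LiCl converts F4 into [2-fluoro-4-(triisopropylsilyloxy)phenyl]magnesium chloride F5.
- F5 is added once to F3 at −40 °C. The C–O bond of the stereocentre is never touched, and the product is 6.

Second: step 6. Lithiation may be unselective (C8, C3'), or the aryllithium next to fluorine may decay or attack a chromone. The fallback sets out from 8 (joined again with 7) and comes back at 16. It puts the side chain on ring A by cross-coupling before ring C exists.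
- NIS in CF3CO2H gives 2,6-difluoro-3-iodo-4-methoxybenzoic acid F6.
- Suzuki–Miyaura coupling on zerovalent palladium (Pd(dppf)Cl2, K3PO4, dioxane–water, 70 °C) with commercial (E)-3-methylbut-1-enylboronic acid pinacol ester gives 2,6-difluoro-4-methoxy-3-[(E)-3-methylbut-1-enyl]benzoic acid F7.
- 1-Chloro-N,N,2-trimethylprop-1-en-1-amine gives 2,6-difluoro-4-methoxy-3-[(E)-3-methylbut-1-enyl]benzoyl chloride F8.
- F8 acylates the lithium enolate of 7 as in step 5 to the 4-aroyl diketone F9.
- Ring closure onto the fluorine remote from the side chain gives 16. The 8-alkenyl isomer from closure at the other fluorine is removed by chromatography.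

Third: step 8. The styrene may compete for the cobalt hydride, and the 5-hydroxy-4-keto unit may bind divalent cobalt. The fallback sets out from 14 and comes back at 20. It unveils the styrene only after the peroxide is in place.
- Step 6 is quenched with aq NH4Cl before MsCl is added, which gives the 5-fluoro benzylic carbinol F10.
- The conditions of step 7, with one more equivalent of NaH, lead through the sulfonylethyl ether carbinol F11 to the 5-hydroxy benzylic carbinol F12, whose only alkene is the isopropenyl group.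
- Co(thd)2, O2 and Et3SiH give the silyl peroxide carbinol F13.
- HF·pyridine gives the hydroperoxide carbinol F14.
- Catalytic pyridinium tosylate with 4 Å sieves in dilute CH2Cl2 at rt ionises the doubly oxygen-activated ortho-hydroxybenzylic alcohol (ortho-quinone methide pathway). Proton loss gives the E-styrene 20. Tertiary hydroperoxides tolerate such mild acid.

**Further compounds**
F1 | step 3 | bis(3-ethoxy-3-oxopropyl)zinc | CCOC(=O)CC[Zn]CCC(=O)OCC
F2 | step 3 | ethyl (S)-4-hydroxy-5-methylhex-5-enoate | CCOC(=O)CC[C@H](O)C(C)=C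
F3 | step 3 | (S)-5-(prop-1-en-2-yl)oxolan-2-one | O=C1CC[C@@H](C(C)=C)O1
F4 | step 3 | (4-bromo-3-fluorophenoxy)triisopropylsilane | CC(C)[Si](Oc1ccc(Br)c(F)c1)(C(C)C)C(C)C
F5 | step 3 | [2-fluoro-4-(triisopropylsilyloxy)phenyl]magnesium chloride | CC(C)[Si](Oc1ccc([Mg]Cl)c(F)c1)(C(C)C)C(C)C
F6 | step 6 | 2,6-difluoro-3-iodo-4-methoxybenzoic acid | COc1cc(F)c(C(=O)O)c(F)c1I
F7 | step 6 | 2,6-difluoro-4-methoxy-3-[(E)-3-methylbut-1-enyl]benzoic acid | COc1cc(F)c(C(=O)O)c(F)c1/C=C/C(C)C
F8 | step 6 | 2,6-difluoro-4-methoxy-3-[(E)-3-methylbut-1-enyl]benzoyl chloride | COc1cc(F)c(C(=O)Cl)c(F)c1/C=C/C(C)C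
F9 | step 6 | 4-aroyl diketone from 7 and F8 (C4 not defined) | COc1cc(F)c(C(=O)C2C[C@@H](C(C)=C)Oc3cc(O[Si](C(C)C)(C(C)C)C(C)C)ccc3C2=O)c(F)c1/C=C/C(C)C
F10 | step 8 | 5-fluoro benzylic carbinol, 6-(1-hydroxy-3-methylbutyl) derivative of 11 (carbinol carbon not defined) | COc1cc2oc3c(c(=O)c2c(F)c1C(O)CC(C)C)C[C@@H](C(C)=C)Oc1cc(O[Si](C(C)C)(C(C)C)C(C)C)ccc1-3
F11 | step 8 | sulfonylethyl ether carbinol, 5-[2-(methylsulfonyl)ethoxy] analogue of F10 | COc1cc2oc3c(c(=O)c2c(OCCS(C)(=O)=O)c1C(O)CC(C)C)C[C@@H](C(C)=C)Oc1cc(O[Si](C(C)C)(C(C)C)C(C)C)ccc1-3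
F12 | step 8 | 5-hydroxy benzylic carbinol, 5-OH analogue of F10 | COc1cc2oc3c(c(=O)c2c(O)c1C(O)CC(C)C)C[C@@H](C(C)=C)Oc1cc(O[Si](C(C)C)(C(C)C)C(C)C)ccc1-3
F13 | step 8 | silyl peroxide carbinol, F12 with bridge R = C(CH3)2OOSiEt3 | COc1cc2oc3c(c(=O)c2c(O)c1C(O)CC(C)C)C[C@@H](C(C)(C)OO[Si](CC)(CC)CC)Oc1cc(O[Si](C(C)C)(C(C)C)C(C)C)ccc1-3
F14 | step 8 | hydroperoxide carbinol, 20 with 6-(1-hydroxy-3-methylbutyl) in place of the alkenyl group | COc1cc2oc3c(c(=O)c2c(O)c1C(O)CC(C)C)C[C@@H](C(C)(C)OO)Oc1cc(O)ccc1-3
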